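The runs were computed with constants of no real substance; scatter was added.

the same everywhere: gas 12 mM (held); temperature 50 °C

|  | starting complex | leaving ligand | remark | time |
|---|---|---|---|---|
| Thursday's | 0.10 M | 2 equiv | the very flask that is asked about, followed so far |  |
| Wednesday's | 0.20 M | 2 equiv | run made earlier |  |
| flask | 0.10 M | 2.00 equiv |  | 20 min |

| run | time / min | complex with one exchanged / % | starting complex / % |
|---|---|---|---|
| Thursday's | 1.33 | 15.1 | 83.0 |
| Thursday's | 2.50 | 22.0 | 77.0 |
| Thursday's | 5.00 | 24.0 | 69.3 |
| Thursday's | 8.00 | 25.2 | 69.1 |
| Thursday's | 15.0 | 27.7 | 71.6 |
| Wednesday's | 0.250 | 3.1 | 98.6 |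
| Wednesday's | 0.667 | 5.1 | 94.2 |
| Wednesday's | 1.33 | 9.3 | 91.3 |
| Wednesday's | 2.00 | 12.0 | 86.0 |
| Wednesday's | 3.00 | 16.4 | 84.8 |

(scatter of a reading: 1 percentage point)

- ochre: at 20 min raise the temperature by 25 K, then wait 20 min
- red: at 20 min add starting complex, 50.0 % of the amount charged, then wait 20 min
- blue: at 20 min take out 90 % of the leaving ligand then present, then wait 20 min
- teal: change nothing and wait 20 min more

- at the start none of incoming ligand is dissolved
- additions leave the volume as it is
- candidate steps: starting complex + incoming ligand <-> leaving ligand + complex with one exchanged; complex with one exchanged + incoming ligand <-> leaving ligand + complex with two exchanged; gas <-> incoming ligand; incoming ligand -> decomposed reagent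
- the earlier runs do not show what temperature does; that part of a forecast is a guess

- complex with one exchanged, in percent of the starting complex first charged, at 20 min
- what to do for the largest gain in complex with one exchanged; "none" if nothing gains more than 2 percentage points (ochre / red / blue / teal / none)
- complex with one exchanged present, in percent of the starting complex first charged, after red
- complex with one exchanged present, in percent of the starting complex first charged, after blue

It is easy to read a flask that stops climbing as a flask short of something, but Thursday's flask stops with 70.0 % of its starting complex still free. That is my mean of the last 3 readings, beside 25.6 % of complex with one exchanged and a gap of 4.37 %, which I book as complex with two exchanged. I read this as a standing balance, thermodynamic rather than kinetic control. Where the forward and back rates of an exchange are equal, dividing one by the other removes time. With leaving ligand at 0.234 M, that leaves 0.0858 M as the plateau quotient: complex formed over the complex it came from, times leaving ligand. The second exchange reads 0.0399 M. I take both to hold while incoming ligand stays at its plateau level, which is my assumption, since the readings do not measure it.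

Which numbers must be good? Time need not be: in Thursday's flask starting complex reads 69.3 % at 5.00 min and 71.6 % at 15.0 min. The early rate enters my reckoning as a time, not as a height: complex with one exchanged forms at a mean 11.4 mM min⁻¹ up to 1.33 min in Thursday's flask and 10.9 mM min⁻¹ up to 3.00 min in Wednesday's, at twice the charge. The second quotient does not touch the plateau, which I read directly, but it matters for blue. Blue leaves 0.0234 M of leaving ligand. At a trial 0.0703 M, complex with one exchanged is 55.0 % without the second exchange and 41.9 % with it.

So I commit to 25.6 % now, and teal stays there. For red, leaving ligand near 0.252 M gives 36.7 %. For blue, the trial's release brings leaving ligand to 0.0785 M, and the middle, 0.0744 M, gives 41.6 %; at Thursday's early rate I estimate that release at 4.49 min, less than the 20 min of waiting. The runs do not show what ochre does. I choose blue, which by my reckoning ends higher than red.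

The forecast gives 28 %, 40 % after red, 53 % after blue and the choice blue, holding that “removing 90% of the leaving ligand pulls the equilibrium strongly forward”; its choice is mine, its blue stands above mine.

The flask gives 25.9 %, then 37.3 % after red and 41.3 % after blue, whose gain of 15 percentage points is the largest.

    starting complex + incoming ligand ⇌ leaving ligand + complex with one exchanged (K = 9.50, k = 0.759 M⁻¹ s⁻¹, Ea = 65.0 kJ mol⁻¹, ΔH = −46.0 kJ mol⁻¹)
    complex with one exchanged + incoming ligand ⇌ leaving ligand + complex with two exchanged (K = 4.60, k = 0.247 M⁻¹ s⁻¹, Ea = 53.0 kJ mol⁻¹, ΔH = −51.0 kJ mol⁻¹)
    gas ⇌ incoming ligand, rate k3*(csat - [incoming ligand]) (kL = 0.0492 s⁻¹)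
    incoming ligand → decomposed reagent (k = 0.0149 s⁻¹, Ea = 97.0 kJ mol⁻¹)
    (constants at 50 °C)

In the flask, incoming ligand stands at 0.00917 M at 10.0 min and 0.00921 M at 200 min. At 20.0 min the flask's leaving ligand is 0.235 M, so the quotient gives 0.365 of complex with one exchanged per starting complex, and the flask holds 25.9 % beside 69.5 %. In the 0.025 M neighbour, leaving ligand is 0.0724 M, so the quotient gives 1.19, and that flask holds 41.5 % beside 34.4 %.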